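**What stood.** The constants of the steps were hidden from me, so I began from the runs and the list of reactions.

| flask | starting material | remark | time |
|---|---|---|---|
| west | 30 mM | run made earlier |  |
| flask | 20 mM |  | 4.0 d |

west run (percent of the starting material charged)

| time / h | target / % | side product / % | starting material / % |
|---|---|---|---|
| 2.50 | 81.6 | 11.3 | 1.3 |
| 4.00 | 88.0 | 11.3 | 0.4 |
| 5.00 | 88.6 | 11.7 | 0 |
| 8.00 | 88.8 | 11.3 | 0 |
| 12.0 | 88.8 | 11.9 | 0 |
| 20.0 | 88.4 | 11.2 | 0 |
| 30.0 | 88.1 | 11.5 | 0 |

(readings scatter by 0.3 percentage points)

- in percentages every species weighs as the starting material in it: one side product counts as two
- the numbers in the tables scatter with a standard deviation of 0.3 percentage points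
- reactions considered so far: intermediate B -> intermediate C; intermediate A <-> intermediate B; starting material -> intermediate A; starting material + intermediate B -> side product; intermediate C -> target

1. share of target in target plus side product at 20 min
2. share of target in target plus side product at 5.0 h
3. share of target in target plus side product at 4.0 d
4. which of target and side product there is more of at 4.0 d

**West readings.** From 5.00 h on, the west run read 0% starting material. Averaged over those readings, it held 88.5% target and 11.5% side product, together 100% of the charge.

**First link.** I scaled the side product directly with the charge, from 30 mM to 20 mM, and got 7.68% for the flask.

**Weak link.** That link was weak: target and side product share one whole, so a rising side percentage pushes the target percentage down. I reforged it from the rates. Intermediate B either passes on to intermediate C or meets starting material, a pseudo-first-order loss, so in the rate of side product over the rate of forming intermediate C, intermediate B cancels and a constant times starting material remains. Among the listed reactions, intermediate C goes on to target, so I counted the final target as what had passed through intermediate C; the ratio I reckoned was therefore one of end totals, not of early shares. I took the decay of starting material as first order, with the same shape at either charge. Integrating over the run then made the final ratio proportional to the charge.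

**Carried ratio.** The west ratio was 0.130, which gave the side ratio per millimolar, side product percent over target percent at the end, divided by the charge (a selectivity factor of my own reckoning): 0.00434 mM⁻¹. For the flask the ratio became 0.0867. Target share is one over one plus that ratio, so I committed to 92.0% target and 7.98% side product, a side share slightly higher than the first link's.

**The forecast.** The forecast gave 50%, 92% and 92%, with target ahead, holding of side product that “its share should scale roughly with concentration”.

**The result.** The flask gave a target share of 57.0% at 20 min, 92.0% at 5.0 h and 92.0% at 4.0 d, with 92.0% target against 8.03% side product.

    intermediate B → intermediate C (k = 0.140 min⁻¹)
    intermediate A ⇌ intermediate B (K = 0.740, k = 0.310 min⁻¹)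
    starting material → intermediate A (k = 0.0270 min⁻¹)
    starting material + intermediate B → side product (k = 0.970 M⁻¹ min⁻¹)
    intermediate C → target (k = 0.0450 min⁻¹)

**Neighbouring flask.** The flask's own side ratio per millimolar came to 0.00436 mM⁻¹, beside the 0.00434 mM⁻¹ I had carried from the west run. I then applied the carried value to the neighbouring flask, charged with 5.0 mM starting material. Its ratio was 0.0217, which gave 97.9% target and 2.12% side product. At 4.00 d that neighbouring flask held 97.8% target and 2.17% side product.

The data come from a simulation with made-up constants.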